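**Retrosynthetic overview**

1. Ring A is the benzene-1,3,5-triol. Its carbon bearing the 2-methylpropanoyl group lies between two C–OH carbons, so the ring is a folded C1–C7 chain. It is cut between that carbon (C6, between the C5 and C7 ketones) and one C–OH neighbour (ester carbon C1): an intramolecular Claisen condensation of a methyl 3,5,7-trioxononanoate that already carries both pyranonylmethyl arms on C2 and C4.
2. Triketo ester ⇒ C5 aldol (oxidation) ⇒ 2-isoxazoline (N–O cleavage). The C5–C7 unit is carried as a nitrile oxide cycloadduct, so C5 is not a ketone while the C3 ketone is built. An aromatic isoxazole is avoided, because its enaminone nitrogen would condense with the C3 ketone to a pyridin-4-one.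
3. Isoxazoline keto ester ⇒ isoxazoline acid (Masamune extension C3→C1, then C2 alkylation with the arm bromide) ⇒ tert-butyl but-3-enoate (α-alkylation with the same bromide, then cycloaddition with the nitrile oxide from 2-methylpropanal).
4. Arm bromide ⇒ 4-hydroxypyranone (O-methylation, C3 bromination, hydroxymethylation, bromination) ⇒ pentan-3-one + malonyl dichloride.
5. Ring order: pyranone ring first (one batch serves both arms), the isoxazoline as a temporary ring, ring A last; cleavage of the two methyl ethers ends the route.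

Key step: step 15

Remark: Ar = 6-ethyl-4-methoxy-5-methyl-2-oxo-2H-pyran-3-yl. The stereocentres formed along the chain (compounds 11 and 16–25) are made without control and are all erased in step 15, so these compounds are carried as mixtures of racemic diastereomers; the target is achiral.

**Route**

Step 1
Reactants: 1 pentan-3-one
Product: 2 (Z)-3-(trimethylsilyloxy)pent-2-ene (Z/E mixture is acceptable)
Conditions: TMSOTf, Et3N, Et2O, 0 °C
Reagents that add atoms: trimethylsilyl trifluoromethanesulfonate C[Si](C)(C)OS(=O)(=O)C(F)(F)F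
Why: Soft enolisation and O-silylation of a symmetrical ketone (silyl enol ether formation) can give only one regioisomer, and the double-bond geometry is lost in step 2.

Step 2
Reactants: 2 (Z)-3-(trimethylsilyloxy)pent-2-ene; 3 malonyl dichloride
Product: 4 6-ethyl-4-hydroxy-5-methyl-2H-pyran-2-one
Conditions: Et2O, −78 °C → rt; aqueous work-up
Reagents that add atoms: none
Why: C-acylation of the silyl enol ether by one acid chloride and O-acylation of the new enol by the other (acylation–lactonisation, a known pyranone synthesis from silyl enol ethers and malonyl dichloride) should close the 4-hydroxy-2-pyranone with methyl at C5 and ethyl at C6.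

Step 3
Reactants: 4 6-ethyl-4-hydroxy-5-methyl-2H-pyran-2-one
Product: 5 6-ethyl-4-methoxy-5-methyl-2H-pyran-2-one
Conditions: Me2SO4, K2CO3, acetone, reflux
Reagents that add atoms: dimethyl sulfate COS(=O)(=O)OC
Why: O-alkylation of the vinylogous acid (Williamson-type) with dimethyl sulfate and K2CO3 favours the 4-methoxy-2-pyranone over the 2-methoxy-4-pyranone and removes the acidic OH before the base steps.

Step 4
Reactants: 5 6-ethyl-4-methoxy-5-methyl-2H-pyran-2-one
Product: 6 3-bromo-6-ethyl-4-methoxy-5-methyl-2H-pyran-2-one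
Conditions: NBS, MeCN, rt, dark
Reagents that add atoms: N-bromosuccinimide O=C1CCC(=O)N1Br
Why: Electrophilic bromination goes to C3, the only ring C–H and the nucleophilic β-carbon of the enol ether; polar, dark conditions suppress allylic radical bromination.

Step 5
Reactants: 6 3-bromo-6-ethyl-4-methoxy-5-methyl-2H-pyran-2-one
Product: 7 6-ethyl-3-(hydroxymethyl)-4-methoxy-5-methyl-2H-pyran-2-one
Conditions: Bu3SnCH2OH, Pd(PPh3)4 (5 mol %), 1,4-dioxane, 90 °C
Reagents that add atoms: (tributylstannyl)methanol OC[Sn](CCCC)(CCCC)CCCC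
Why: Stille coupling: zerovalent palladium inserts into the C3–Br bond of the α-bromo enoate and the hydroxymethyl group is transferred from tin under neutral conditions that leave the lactone and enol ether alone.

Step 6
Reactants: 7 6-ethyl-3-(hydroxymethyl)-4-methoxy-5-methyl-2H-pyran-2-one
Product: 8 3-(bromomethyl)-6-ethyl-4-methoxy-5-methyl-2H-pyran-2-one
Conditions: CBr4, PPh3, CH2Cl2, 0 °C
Reagents that add atoms: tetrabromomethane BrC(Br)(Br)Br
Why: The Appel reaction turns the primary alcohol into the bromide without acid, so the methyl enol ether is not cleaved; 8 is used at once for steps 7 and 12.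

Step 7
Reactants: 9 tert-butyl but-3-enoate; 8 3-(bromomethyl)-6-ethyl-4-methoxy-5-methyl-2H-pyran-2-one
Product: 11 tert-butyl 2-(ArCH2)but-3-enoate (racemic), via lithium dienolate 10 (not isolated)
Conditions: LiN(iPr)2, THF, −78 °C; then 8, −78 → −40 °C
Reagents that add atoms: none
Why: Lithium ester dienolates are alkylated at the α-carbon (deconjugative enolate alkylation, SN2 on the activated primary bromide), which places the arm of the future C4 next to a vinyl group; the new stereocentre is racemic and is erased in step 15.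

Step 8
Reactants: 12 2-methylpropanal
Product: 13 (E)-2-methylpropanal oxime (E/Z mixture is acceptable)
Conditions: NH2OH (50% in H2O), EtOH, 0 °C → rt
Reagents that add atoms: hydroxylamine NO
Why: Oxime condensation of an unhindered aldehyde is reliable and gives the precursor of the nitrile oxide.

Step 9
Reactants: 13 (E)-2-methylpropanal oxime; 11 tert-butyl 2-(ArCH2)but-3-enoate
Product: 16 tert-butyl 3-Ar-2-[3-(propan-2-yl)-4,5-dihydro-1,2-oxazol-5-yl]propanoate (diastereomer mixture), via N-hydroxy-2-methylpropanimidoyl chloride 14 (not isolated), via 2-methylpropanenitrile oxide 15 (not isolated)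
Conditions: NCS, DMF, rt; then 11, Et3N (slow addition), CH2Cl2, 0 °C → rt
Reagents that add atoms: none
Why: Huisgen 1,3-dipolar cycloaddition of the nitrile oxide to the monosubstituted alkene gives the 5-substituted 2-isoxazoline regioselectively, a masked aldol of the C5–C7 unit; the tetrasubstituted pyranone double bonds are poor dipolarophiles, and the two stereocentres are uncontrolled and later destroyed.

Step 10
Reactants: 16 tert-butyl 3-Ar-2-[3-(propan-2-yl)-4,5-dihydro-1,2-oxazol-5-yl]propanoate
Product: 17 3-Ar-2-[3-(propan-2-yl)-4,5-dihydro-1,2-oxazol-5-yl]propanoic acid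
Conditions: TFA, CH2Cl2, 0 °C → rt
Reagents that add atoms: none
Why: Acidolysis of the tert-butyl ester (loss of 2-methylpropene) frees the acid without hydroxide, which spares the pyranone lactone; the isoxazoline and the methyl enol ether tolerate TFA.

Step 11
Reactants: 17 3-Ar-2-[3-(propan-2-yl)-4,5-dihydro-1,2-oxazol-5-yl]propanoic acid; 18 potassium methyl malonate
Product: 21 methyl 5-Ar-3-oxo-4-[3-(propan-2-yl)-4,5-dihydro-1,2-oxazol-5-yl]pentanoate, via acyl imidazolide 19 (not isolated), via magnesium enolate of the malonate half-ester 20 (not isolated)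
Conditions: CDI, THF, rt; then 18, MgCl2, Et3N, MeCN, rt → 40 °C; 1 M HCl work-up
Reagents that add atoms: none
Why: Masamune–Brooks decarboxylative Claisen condensation: the magnesium malonate enolate is C-acylated by the acyl imidazolide and loses CO2, giving the C1–C3 β-keto ester under mild base that does not touch the acidic 6-ethyl CH2 of the pyranone.

Step 12
Reactants: 21 methyl 5-Ar-3-oxo-4-[3-(propan-2-yl)-4,5-dihydro-1,2-oxazol-5-yl]pentanoate; 8 3-(bromomethyl)-6-ethyl-4-methoxy-5-methyl-2H-pyran-2-one
Product: 22 methyl 5-Ar-2-(ArCH2)-3-oxo-4-[3-(propan-2-yl)-4,5-dihydro-1,2-oxazol-5-yl]pentanoate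
Conditions: K2CO3, acetone, 0 °C → rt
Reagents that add atoms: none
Why: The C2 methylene is by far the most acidic carbon of 21 and its enolate is C-alkylated by the activated primary bromide (β-keto ester alkylation); one equivalent of 8 limits dialkylation, and the new stereocentre is uncontrolled and later erased.

Step 13
Reactants: 22 methyl 5-Ar-2-(ArCH2)-3-oxo-4-[3-(propan-2-yl)-4,5-dihydro-1,2-oxazol-5-yl]pentanoate
Product: 24 methyl 2,4-bis(ArCH2)-5-hydroxy-8-methyl-3,7-dioxononanoate, via β-hydroxy ketimine 23 (not isolated)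
Conditions: H2 (1 atm), Raney Ni, B(OH)3, MeOH/H2O (5:1), rt
Reagents that add atoms: water O
Why: Hydrogenolysis of the isoxazoline N–O bond gives the β-hydroxy ketimine, which the boric acid/water buffer hydrolyses at once (reductive isoxazoline-to-aldol unmasking), so the C7 ketone is released before the nitrogen can condense with the C3 ketone; the pyranones and the β-keto ester should not be reduced at 1 atm.

Step 14
Reactants: 24 methyl 2,4-bis(ArCH2)-5-hydroxy-8-methyl-3,7-dioxononanoate
Product: 25 methyl 2,4-bis(ArCH2)-8-methyl-3,5,7-trioxononanoate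
Conditions: Dess–Martin periodinane, CH2Cl2, 0 °C → rt
Reagents that add atoms: none
Why: Dess–Martin oxidation converts the C5 carbinol into the ketone under near-neutral conditions, avoiding the base that would lactonise the triketo ester and the strong acid that would dehydrate it to a 4-pyranone.

Step 15
Reactants: 25 methyl 2,4-bis(ArCH2)-8-methyl-3,5,7-trioxononanoate
Product: 26 3,3'-{[2,4,6-trihydroxy-5-(2-methylpropanoyl)-1,3-phenylene]bis(methylene)}bis(6-ethyl-4-methoxy-5-methyl-2H-pyran-2-one)
Conditions: NaOMe (5 equiv), MeOH, 0 °C → rt; then 1 M HCl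
Reagents that add atoms: none
Why: Methoxide converts 25 into its polyenolate; the C6 carbon, flanked by the C5 and C7 carbonyls, adds to the C1 ester carbonyl, methoxide leaves, and the resulting 2-acylcyclohexane-1,3,5-trione enolises to the phenol, whose deprotonation makes the sequence irreversible. The closest known reaction type is the base-mediated Claisen (Dieckmann-type) cyclisation of 3,5,7-triketo esters to acylphloroglucinols. Ring A closes in a 6-exo-trig mode by forming the C6–C1 bond. No stereocentre is formed, and the C2 and C4 centres of 25 become sp2 ring carbons. The step needs C-acylation at C6 to win over aldol closure of C2 onto C7 and over enol-lactonisation of the C5 oxygen onto C1: the arm on C2 makes the aldol product non-aromatisable and therefore reversible, the enol lactone is reopened by methoxide, and only the Claisen product is drained by aromatisation. Methoxide in methanol is chosen so that addition–elimination at C4 of the 4-methoxypyranones and transesterification at C1 are degenerate, and the low temperature should keep opening of the hindered arm lactones slower than the intramolecular closure.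

Step 16
Reactants: 26 3,3'-{[2,4,6-trihydroxy-5-(2-methylpropanoyl)-1,3-phenylene]bis(methylene)}bis(6-ethyl-4-methoxy-5-methyl-2H-pyran-2-one)
Product: 27 3,3'-{[2,4,6-trihydroxy-5-(2-methylpropanoyl)-1,3-phenylene]bis(methylene)}bis(6-ethyl-4-hydroxy-5-methyl-2H-pyran-2-one) (CNP0277086.0)
Conditions: BBr3 (8 equiv), CH2Cl2, −78 → 0 °C; then H2O
Reagents that add atoms: none
Why: Lewis acid ether cleavage (BBr3 demethylation): boron coordinates each vinylogous ester, bromide removes the methyl group by SN2, and hydrolysis frees the two pyranone 4-hydroxyls; the aryl ketone, the lactones and the methylene bridges should survive at low temperature.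

**Compound list**

1 | pentan-3-one | CCC(=O)CC | starting material
2 | (Z)-3-(trimethylsilyloxy)pent-2-ene | C/C=C(/CC)O[Si](C)(C)C | intermediate
3 | malonyl dichloride (propanedioyl dichloride) | O=C(Cl)CC(Cl)=O | starting material
4 | 6-ethyl-4-hydroxy-5-methyl-2H-pyran-2-one | CCc1oc(=O)cc(O)c1C | intermediate
5 | 6-ethyl-4-methoxy-5-methyl-2H-pyran-2-one | CCc1oc(=O)cc(OC)c1C | intermediate
6 | 3-bromo-6-ethyl-4-methoxy-5-methyl-2H-pyran-2-one | CCc1oc(=O)c(Br)c(OC)c1C | intermediate
7 | 6-ethyl-3-(hydroxymethyl)-4-methoxy-5-methyl-2H-pyran-2-one | CCc1oc(=O)c(CO)c(OC)c1C | intermediate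
8 | 3-(bromomethyl)-6-ethyl-4-methoxy-5-methyl-2H-pyran-2-one | CCc1oc(=O)c(CBr)c(OC)c1C | intermediate
9 | tert-butyl but-3-enoate | C=CCC(=O)OC(C)(C)C | starting material
10 | lithium 1-(tert-butoxy)buta-1,3-dien-1-olate (lithium dienolate) | C=CC=C([O-])OC(C)(C)C.[Li+] | intermediate (not isolated)
11 | tert-butyl 2-[(6-ethyl-4-methoxy-5-methyl-2-oxo-2H-pyran-3-yl)methyl]but-3-enoate (racemic) | C=CC(Cc1c(OC)c(C)c(CC)oc1=O)C(=O)OC(C)(C)C | intermediate
12 | 2-methylpropanal (isobutyraldehyde) | CC(C)C=O | starting material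
13 | (E)-2-methylpropanal oxime | CC(C)/C=N/O | intermediate
14 | N-hydroxy-2-methylpropanimidoyl chloride | CC(C)C(Cl)=NO | intermediate (not isolated)
15 | 2-methylpropanenitrile oxide | CC(C)C#[N+][O-] | intermediate (not isolated)
16 | tert-butyl 3-(6-ethyl-4-methoxy-5-methyl-2-oxo-2H-pyran-3-yl)-2-[3-(propan-2-yl)-4,5-dihydro-1,2-oxazol-5-yl]propanoate (diastereomer mixture) | CC(C)C1=NOC(C1)C(Cc1c(OC)c(C)c(CC)oc1=O)C(=O)OC(C)(C)C | intermediate
17 | 3-(6-ethyl-4-methoxy-5-methyl-2-oxo-2H-pyran-3-yl)-2-[3-(propan-2-yl)-4,5-dihydro-1,2-oxazol-5-yl]propanoic acid (diastereomer mixture) | CC(C)C1=NOC(C1)C(Cc1c(OC)c(C)c(CC)oc1=O)C(=O)O | intermediate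
18 | potassium methyl malonate (potassium 3-methoxy-3-oxopropanoate) | COC(=O)CC(=O)[O-].[K+] | starting material
19 | 1-{3-(6-ethyl-4-methoxy-5-methyl-2-oxo-2H-pyran-3-yl)-2-[3-(propan-2-yl)-4,5-dihydro-1,2-oxazol-5-yl]propanoyl}-1H-imidazole | CC(C)C1=NOC(C1)C(Cc1c(OC)c(C)c(CC)oc1=O)C(=O)n1ccnc1 | intermediate (not isolated)
20 | magnesium 3-methoxy-3-oxidoprop-2-enoate (magnesium enolate of the malonate half-ester) | COC([O-])=CC(=O)[O-].[Mg+2] | intermediate (not isolated)
21 | methyl 5-(6-ethyl-4-methoxy-5-methyl-2-oxo-2H-pyran-3-yl)-3-oxo-4-[3-(propan-2-yl)-4,5-dihydro-1,2-oxazol-5-yl]pentanoate (diastereomer mixture) | COC(=O)CC(=O)C(Cc1c(OC)c(C)c(CC)oc1=O)C1CC(C(C)C)=NO1 | intermediate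
22 | methyl 5-(6-ethyl-4-methoxy-5-methyl-2-oxo-2H-pyran-3-yl)-2-[(6-ethyl-4-methoxy-5-methyl-2-oxo-2H-pyran-3-yl)methyl]-3-oxo-4-[3-(propan-2-yl)-4,5-dihydro-1,2-oxazol-5-yl]pentanoate (diastereomer mixture) | COC(=O)C(Cc1c(OC)c(C)c(CC)oc1=O)C(=O)C(Cc1c(OC)c(C)c(CC)oc1=O)C1CC(C(C)C)=NO1 | intermediate
23 | methyl 2,4-bis[(6-ethyl-4-methoxy-5-methyl-2-oxo-2H-pyran-3-yl)methyl]-5-hydroxy-7-imino-8-methyl-3-oxononanoate | COC(=O)C(Cc1c(OC)c(C)c(CC)oc1=O)C(=O)C(Cc1c(OC)c(C)c(CC)oc1=O)C(O)CC(=N)C(C)C | intermediate (not isolated)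
24 | methyl 2,4-bis[(6-ethyl-4-methoxy-5-methyl-2-oxo-2H-pyran-3-yl)methyl]-5-hydroxy-8-methyl-3,7-dioxononanoate (diastereomer mixture) | COC(=O)C(Cc1c(OC)c(C)c(CC)oc1=O)C(=O)C(Cc1c(OC)c(C)c(CC)oc1=O)C(O)CC(=O)C(C)C | intermediate
25 | methyl 2,4-bis[(6-ethyl-4-methoxy-5-methyl-2-oxo-2H-pyran-3-yl)methyl]-8-methyl-3,5,7-trioxononanoate (diastereomer and enol mixture) | COC(=O)C(Cc1c(OC)c(C)c(CC)oc1=O)C(=O)C(Cc1c(OC)c(C)c(CC)oc1=O)C(=O)CC(=O)C(C)C | intermediate
26 | 3,3'-{[2,4,6-trihydroxy-5-(2-methylpropanoyl)-1,3-phenylene]bis(methylene)}bis(6-ethyl-4-methoxy-5-methyl-2H-pyran-2-one) | CC(C)C(=O)c1c(O)c(Cc2c(OC)c(C)c(CC)oc2=O)c(O)c(Cc2c(OC)c(C)c(CC)oc2=O)c1O | intermediate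
27 | 3,3'-{[2,4,6-trihydroxy-5-(2-methylpropanoyl)-1,3-phenylene]bis(methylene)}bis(6-ethyl-4-hydroxy-5-methyl-2H-pyran-2-one) (CNP0277086.0) | CCc1oc(=O)c(Cc2c(O)c(Cc3c(O)c(C)c(CC)oc3=O)c(O)c(C(=O)C(C)C)c2O)c(O)c1C | target

**Step count and risks**

Total step count: 16. Longest linear sequence: 15 steps (steps 1–7 and 9–16, from pentan-3-one); step 8 is a one-step side branch.

Steps most likely to fail:

1. Step 15 (ring A Claisen closure). Enol-lactonisation of the C5 oxygen onto C1, or methoxide opening of the arm lactones, may outrun C-acylation at C6, and retro-Claisen cleavage of the chain may consume the triketo ester. The fallback makes ring A first and uses known methylene-bridging chemistry; it sets out from 4 and comes back to the route at 27. Friedel–Crafts acylation of commercial benzene-1,3,5-triol with 2-methylpropanoyl chloride (AlCl3, nitrobenzene/CH2Cl2) should give 2-methyl-1-(2,4,6-trihydroxyphenyl)propan-1-one F1. Pyranone 4 (2 equiv) with Me2N=CH2+ I− should give the Mannich base 3-[(dimethylamino)methyl]-6-ethyl-4-hydroxy-5-methyl-2H-pyran-2-one F2. On warming, this loses dimethylamine to give 6-ethyl-5-methyl-3-methylidene-2H-pyran-2,4(3H)-dione F3. F1 adds through its two free ring carbons to two molecules of F3 (Michael-type C-alkylation) and should give 27 directly, so compounds 5–26 are not needed.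

2. Step 13 (isoxazoline unmasking). The transient ketimine nitrogen may condense with the C3 ketone (six-membered cyclic imine, then a pyridine) faster than it is hydrolysed, or the aldol may dehydrate or undergo retro-aldol cleavage. The fallback removes the carbonyl partner before the nitrogen is set free; it sets out from 22 and comes back at 25. NaBH4 (MeOH, 0 °C) should reduce only the C3 ketone and give methyl 5-Ar-2-(ArCH2)-3-hydroxy-4-[3-(propan-2-yl)-4,5-dihydro-1,2-oxazol-5-yl]pentanoate F4. Hydrogenolysis under the conditions of step 13 then passes through methyl 2,4-bis(ArCH2)-3,5-dihydroxy-7-imino-8-methylnonanoate F5 (not isolated) to methyl 2,4-bis(ArCH2)-3,5-dihydroxy-8-methyl-7-oxononanoate F6. Dess–Martin periodinane in excess oxidises both carbinols and should give 25.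

3. Step 5 (Stille hydroxymethylation). Transfer of the hydroxymethyl group from tin may be slow, so that protodestannylation and reduction of the C–Br bond take over. The fallback introduces the carbon as a vinyl group and cleaves it; it sets out from 6 and comes back at 7. Stille coupling with tributyl(vinyl)stannane (Pd(PPh3)4, toluene, 100 °C) should give 3-ethenyl-6-ethyl-4-methoxy-5-methyl-2H-pyran-2-one F7. OsO4 (cat.) with NaIO4 (2,6-lutidine, dioxane/H2O) cleaves the vinyl group through 3-(1,2-dihydroxyethyl)-6-ethyl-4-methoxy-5-methyl-2H-pyran-2-one F8 (not isolated) to 6-ethyl-4-methoxy-5-methyl-2-oxo-2H-pyran-3-carbaldehyde F9. NaBH4 (MeOH, 0 °C) then gives 7.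

**Further compounds**

F1 | step 15 | 2-methyl-1-(2,4,6-trihydroxyphenyl)propan-1-one | CC(C)C(=O)c1c(O)cc(O)cc1O
F2 | step 15 | 3-[(dimethylamino)methyl]-6-ethyl-4-hydroxy-5-methyl-2H-pyran-2-one | CCc1oc(=O)c(CN(C)C)c(O)c1C
F3 | step 15 | 6-ethyl-5-methyl-3-methylidene-2H-pyran-2,4(3H)-dione | CCC1=C(C)C(=O)C(=C)C(=O)O1
F4 | step 13 | methyl 5-(6-ethyl-4-methoxy-5-methyl-2-oxo-2H-pyran-3-yl)-2-[(6-ethyl-4-methoxy-5-methyl-2-oxo-2H-pyran-3-yl)methyl]-3-hydroxy-4-[3-(propan-2-yl)-4,5-dihydro-1,2-oxazol-5-yl]pentanoate | COC(=O)C(Cc1c(OC)c(C)c(CC)oc1=O)C(O)C(Cc1c(OC)c(C)c(CC)oc1=O)C1CC(C(C)C)=NO1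
F5 | step 13 | methyl 2,4-bis[(6-ethyl-4-methoxy-5-methyl-2-oxo-2H-pyran-3-yl)methyl]-3,5-dihydroxy-7-imino-8-methylnonanoate | COC(=O)C(Cc1c(OC)c(C)c(CC)oc1=O)C(O)C(Cc1c(OC)c(C)c(CC)oc1=O)C(O)CC(=N)C(C)C
F6 | step 13 | methyl 2,4-bis[(6-ethyl-4-methoxy-5-methyl-2-oxo-2H-pyran-3-yl)methyl]-3,5-dihydroxy-8-methyl-7-oxononanoate | COC(=O)C(Cc1c(OC)c(C)c(CC)oc1=O)C(O)C(Cc1c(OC)c(C)c(CC)oc1=O)C(O)CC(=O)C(C)C
F7 | step 5 | 3-ethenyl-6-ethyl-4-methoxy-5-methyl-2H-pyran-2-one | CCc1oc(=O)c(C=C)c(OC)c1C
F8 | step 5 | 3-(1,2-dihydroxyethyl)-6-ethyl-4-methoxy-5-methyl-2H-pyran-2-one | CCc1oc(=O)c(C(O)CO)c(OC)c1C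
F9 | step 5 | 6-ethyl-4-methoxy-5-methyl-2-oxo-2H-pyran-3-carbaldehyde | CCc1oc(=O)c(C=O)c(OC)c1C
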